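**Retrosynthetic overview**

- The target is (2R,3S)-naringenin bonded through C3 to C8'' of apigenin 7''-O-sulfate. The strategy rests on ring C of the flavanone: O1–C2–C3–C4 fused to phloroglucinol ring A, with trans aryl groups on C2 and C3 in the pattern of an (E)-stilbene.
- Late disconnections: O7''–S (sulfation of the one free phenol, every other hydroxyl being a benzyl ether) and C4=O (hydride abstraction at the C4 methylene of a chroman, then alcohol oxidation).
- Key disconnection: O1–C2 and C3–C4, an inverse-demand oxa-Diels–Alder reaction of the ring A ortho-quinone methide with an (E)-8''-(4-benzyloxystyryl)flavone under a chiral Brønsted acid. O7'' carries an acetate in this step, so that the flavonyl ring is a poor cation stabiliser and O7'' cannot capture a cation at the alkene or, later, at C4.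
- The stilbene comes from a Mizoroki–Heck coupling of an 8-iodoflavone (from apigenin) with 4-benzyloxystyrene; the methide precursor is the 2-hydroxybenzyl alcohol from 2,4,6-trihydroxybenzaldehyde.
- Ring order: the flavone rings come with apigenin and ring A with the aldehyde; ring C of the flavanone is the only ring made, in the key step.

Key step: step 9

Locants: the flavanone unit is unprimed (its 2-aryl ring primed); the flavone unit is double-primed (its 2''-aryl ring triple-primed). Free flavone intermediates carry ordinary flavone numbering.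

Assumption 1: the (R)-configured acid of step 9 is taken to give the 2R,3S product; should the first run give the mirror image, the (S)-acid is used with nothing else changed.

Assumption 2: the target is drawn as the free hydrogen sulfate; it is made as the sodium salt and set free with one equivalent of acid in the last operation, the salt being the form to store.

**Route**

Step 1
Reactants: 1 2,4,6-trihydroxybenzaldehyde
Product: 2 2,4-bis(benzyloxy)-6-hydroxybenzaldehyde
Conditions: BnBr (2.1 equiv), K2CO3, DMF, 0 °C → rt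
Reagents that add atoms: benzyl bromide, BrCc1ccccc1
Why: Williamson ether synthesis: the para-OH and one ortho-OH are benzylated, while the second ortho-OH, hydrogen-bonded to the aldehyde, is the least reactive and should stay free.

Step 2
Reactants: 2 2,4-bis(benzyloxy)-6-hydroxybenzaldehyde
Product: 3 3,5-bis(benzyloxy)-2-(hydroxymethyl)phenol
Conditions: NaBH4, THF/MeOH, 0 °C, pH 7 work-up, used at once
Reagents that add atoms: none
Why: Borohydride reduction of the aldehyde to the benzylic alcohol; it is run cold, briefly and worked up at neutral pH because this electron-rich 2-hydroxybenzyl alcohol ionises easily, so 3 goes directly into step 9.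

Step 3
Reactants: 4 apigenin
Product: 5 5-hydroxy-2-(4-hydroxyphenyl)-7-(methoxymethoxy)-4H-chromen-4-one
Conditions: MOMCl (1.05 equiv), iPr2NEt (1.2 equiv), DMF, −10 °C → rt
Reagents that add atoms: chloromethyl methyl ether, COCCl
Why: Williamson-type O-alkylation with one equivalent of the chloromethyl ether should take the most acidic phenol, 7-OH (para to the acyl carbon of ring A), ahead of 4'-OH and of the chelated 5-OH.

Step 4
Reactants: 5 5-hydroxy-2-(4-hydroxyphenyl)-7-(methoxymethoxy)-4H-chromen-4-one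
Product: 6 5-(benzyloxy)-2-[4-(benzyloxy)phenyl]-7-(methoxymethoxy)-4H-chromen-4-one
Conditions: BnBr (3 equiv), K2CO3, DMF, 70 °C
Reagents that add atoms: benzyl bromide, BrCc1ccccc1
Why: Williamson ether synthesis; heating in DMF overcomes the hydrogen bond of 5-OH to the C4 carbonyl, and the acetal ether at O7 is stable to base.

Step 5
Reactants: 6 5-(benzyloxy)-2-[4-(benzyloxy)phenyl]-7-(methoxymethoxy)-4H-chromen-4-one
Product: 7 5-(benzyloxy)-2-[4-(benzyloxy)phenyl]-8-iodo-7-(methoxymethoxy)-4H-chromen-4-one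
Conditions: NIS (1.1 equiv), TFA (0.2 equiv), MeCN/CH2Cl2, 0 °C → rt
Reagents that add atoms: N-iodosuccinimide, O=C1CCC(=O)N1I
Why: Electrophilic aromatic iodination; with O5 alkylated, 5,7-dialkoxyflavones are attacked at C8 (between O7 and the ring oxygen) and not at C6 (between two alkoxy groups), and ring A is far more electron-rich than the 2-aryl ring or C3.

Step 6
Reactants: 7 5-(benzyloxy)-2-[4-(benzyloxy)phenyl]-8-iodo-7-(methoxymethoxy)-4H-chromen-4-one
Product: 8 5-(benzyloxy)-2-[4-(benzyloxy)phenyl]-7-hydroxy-8-iodo-4H-chromen-4-one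
Conditions: 3 M HCl (aq), MeOH/THF, 50 °C
Reagents that add atoms: none
Why: Acid-catalysed acetal cleavage of the methoxymethyl ether; it is done before the alkene is installed, so that no ortho-hydroxystilbene is ever exposed to acid, and the benzyl ethers and the aryl iodide should survive dilute HCl.

Step 7
Reactants: 8 5-(benzyloxy)-2-[4-(benzyloxy)phenyl]-7-hydroxy-8-iodo-4H-chromen-4-one
Product: 9 5-(benzyloxy)-2-[4-(benzyloxy)phenyl]-8-iodo-4-oxo-4H-chromen-7-yl acetate
Conditions: Ac2O, pyridine, DMAP (cat.), CH2Cl2, rt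
Reagents that add atoms: acetic anhydride, CC(=O)OC(C)=O
Why: DMAP-catalysed acylation of the phenol; the acetate makes O7 a weak donor and a non-nucleophile for steps 9 and 10 and keeps it distinct from the benzyl ethers for the late sulfation.

Step 8
Reactants: 9 5-(benzyloxy)-2-[4-(benzyloxy)phenyl]-8-iodo-4-oxo-4H-chromen-7-yl acetate; 10 4-benzyloxystyrene
Product: 11 5-(benzyloxy)-2-[4-(benzyloxy)phenyl]-8-[(E)-2-(4-benzyloxyphenyl)ethenyl]-4-oxo-4H-chromen-7-yl acetate
Conditions: Pd(OAc)2 (10 mol %), P(o-tol)3 (20 mol %), NaOAc, Bu4NBr, DMAc, 100 °C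
Reagents that add atoms: none
Why: Mizoroki–Heck reaction: zerovalent palladium formed in situ adds into the C8–I bond, the styrene inserts at its terminal carbon and syn β-hydride elimination gives the (E)-stilbene; acetate as the base cannot harm the aryl acetate.

Step 9
Reactants: 3 3,5-bis(benzyloxy)-2-(hydroxymethyl)phenol; 11 5-(benzyloxy)-2-[4-(benzyloxy)phenyl]-8-[(E)-2-(4-benzyloxyphenyl)ethenyl]-4-oxo-4H-chromen-7-yl acetate
Product: 13 8-{(2R,3S)-5,7-bis(benzyloxy)-2-[4-(benzyloxy)phenyl]chroman-3-yl}-5-(benzyloxy)-2-[4-(benzyloxy)phenyl]-4-oxo-4H-chromen-7-yl acetate (2,3-trans), via ortho-quinone methide 12 (not isolated)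
Conditions: (R)-3,3'-bis(2,4,6-triisopropylphenyl)-1,1'-binaphthyl-2,2'-diyl N-triflylphosphoramide (10 mol %), 4 Å MS, CH2Cl2, −20 → 0 °C, 3 (2.5 equiv) added over 6 h by syringe pump
Reagents that add atoms: none
Why: The acid ionises the benzylic alcohol of 3 to ortho-quinone methide 12 and holds it as a hydrogen-bonded ion pair; the alkene carbon bearing the flavonyl group attacks the methide carbon (C3–C4) and the 4-benzyloxybenzylic cation developing at C2 is taken by the quinone oxygen (O1–C2) in one concerted, asynchronous inverse-demand oxa-Diels–Alder event. The closest known reaction type is the chiral Brønsted acid (N-triflylphosphoramide) catalysed [4+2] of in situ ortho-quinone methides with styrenes that carry no binding group. Ring C is closed intermolecularly by this [4+2], the second bond being the six-membered O1–C2 closure onto the benzylic cation. C2 and C3 are set together: suprafacial addition carries the E geometry into the 2,3-trans relation (also the thermodynamic outcome should closure be stepwise), and the chiral anion shields one face of bound 12 so that the alkene adds from the open face to give 2R,3S. The step needs regiocontrol (flavonyl at C3, not C2): the 7''-acetoxy group and the pyranone oxygen are weak donors and the di-ortho-substituted flavonyl ring is twisted out of the alkene plane, so the positive charge settles on the 4-benzyloxyphenyl carbon. Slow addition of 3 keeps the methide from condensing with itself or with its precursor.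

Step 10
Reactants: 13 8-{(2R,3S)-5,7-bis(benzyloxy)-2-[4-(benzyloxy)phenyl]chroman-3-yl}-5-(benzyloxy)-2-[4-(benzyloxy)phenyl]-4-oxo-4H-chromen-7-yl acetate
Product: 14 8-{(2R,3R,4R)-5,7-bis(benzyloxy)-2-[4-(benzyloxy)phenyl]-4-hydroxychroman-3-yl}-5-(benzyloxy)-2-[4-(benzyloxy)phenyl]-4-oxo-4H-chromen-7-yl acetate (3,4-trans alcohol; a C4 epimer would converge in step 11)
Conditions: DDQ (1.3 equiv), CH2Cl2/H2O (18:1), 0 °C → rt
Reagents that add atoms: water, O
Why: DDQ abstracts hydride from C4, the only methylene whose cation is stabilised by the ortho and para oxygens of ring A, and water captures the cation anti to the C3 aryl group (a known C4 functionalisation of benzylated flavans); C2 and C3 are untouched, the C4 configuration is lost in step 11, and the acetate keeps O7'' from closing a five-membered ether onto C4.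

Step 11
Reactants: 14 8-{(2R,3R,4R)-5,7-bis(benzyloxy)-2-[4-(benzyloxy)phenyl]-4-hydroxychroman-3-yl}-5-(benzyloxy)-2-[4-(benzyloxy)phenyl]-4-oxo-4H-chromen-7-yl acetate
Product: 15 8-{(2R,3S)-5,7-bis(benzyloxy)-2-[4-(benzyloxy)phenyl]-4-oxochroman-3-yl}-5-(benzyloxy)-2-[4-(benzyloxy)phenyl]-4-oxo-4H-chromen-7-yl acetate
Conditions: Dess–Martin periodinane, CH2Cl2, 0 °C → rt
Reagents that add atoms: none
Why: Dess–Martin oxidation of the secondary benzylic alcohol under non-basic conditions, so the now enolisable C3 is not put at risk; its trans configuration is in any case the thermodynamic one.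

Step 12
Reactants: 15 8-{(2R,3S)-5,7-bis(benzyloxy)-2-[4-(benzyloxy)phenyl]-4-oxochroman-3-yl}-5-(benzyloxy)-2-[4-(benzyloxy)phenyl]-4-oxo-4H-chromen-7-yl acetate
Product: 16 8-{(2R,3S)-5,7-bis(benzyloxy)-2-[4-(benzyloxy)phenyl]-4-oxochroman-3-yl}-5-(benzyloxy)-2-[4-(benzyloxy)phenyl]-7-hydroxy-4H-chromen-4-one
Conditions: NH4OAc (10 equiv), MeOH/THF/H2O, rt
Reagents that add atoms: none
Why: Mild, near-neutral transesterification of the electron-poor aryl acetate to methanol; strong base is avoided because the flavanone could open at O1–C2 by E1cB and lose both stereocentres.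

Step 13
Reactants: 16 8-{(2R,3S)-5,7-bis(benzyloxy)-2-[4-(benzyloxy)phenyl]-4-oxochroman-3-yl}-5-(benzyloxy)-2-[4-(benzyloxy)phenyl]-7-hydroxy-4H-chromen-4-one
Product: 17 sodium 8-{(2R,3S)-5,7-bis(benzyloxy)-2-[4-(benzyloxy)phenyl]-4-oxochroman-3-yl}-5-(benzyloxy)-2-[4-(benzyloxy)phenyl]-4-oxo-4H-chromen-7-yl sulfate
Conditions: SO3·pyridine (5 equiv), pyridine, 45 °C; then aq NaHCO3
Reagents that add atoms: sulfur trioxide–pyridine complex, O=S(=O)([O-])[n+]1ccccc1; sodium hydrogen carbonate, [Na+].OC([O-])=O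
Why: O-sulfonation of a phenol by a sulfur trioxide–amine complex; 7''-OH is the only free hydroxyl, so the site of sulfation is fixed by protection.

Step 14
Reactants: 17 sodium 8-{(2R,3S)-5,7-bis(benzyloxy)-2-[4-(benzyloxy)phenyl]-4-oxochroman-3-yl}-5-(benzyloxy)-2-[4-(benzyloxy)phenyl]-4-oxo-4H-chromen-7-yl sulfate
Product: 18 8-[(2R,3S)-5,7-dihydroxy-2-(4-hydroxyphenyl)-4-oxochroman-3-yl]-5-hydroxy-2-(4-hydroxyphenyl)-4-oxo-4H-chromen-7-yl hydrogen sulfate (target)
Conditions: H2 (1 atm), 10% Pd/C, THF/MeOH, rt; then aq HCl (1.0 equiv), 0 °C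
Reagents that add atoms: none
Why: Palladium-catalysed hydrogenolysis of the five aryl benzyl ethers under neutral, low-pressure conditions that aryl sulfate salts, the flavone enone and the electron-rich aryl ketone are expected to survive; one equivalent of acid then converts the sodium salt into the hydrogen sulfate without touching C2 or C3.

**Compound list**

1 | 2,4,6-trihydroxybenzaldehyde | O=Cc1c(O)cc(O)cc1O | starting material
2 | 2,4-bis(benzyloxy)-6-hydroxybenzaldehyde | O=Cc1c(O)cc(OCc2ccccc2)cc1OCc1ccccc1 | intermediate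
3 | 3,5-bis(benzyloxy)-2-(hydroxymethyl)phenol | OCc1c(O)cc(OCc2ccccc2)cc1OCc1ccccc1 | intermediate
4 | apigenin | O=c1cc(-c2ccc(O)cc2)oc2cc(O)cc(O)c12 | starting material
5 | 5-hydroxy-2-(4-hydroxyphenyl)-7-(methoxymethoxy)-4H-chromen-4-one | O=c1cc(-c2ccc(O)cc2)oc2cc(OCOC)cc(O)c12 | intermediate
6 | 5-(benzyloxy)-2-[4-(benzyloxy)phenyl]-7-(methoxymethoxy)-4H-chromen-4-one | O=c1cc(-c2ccc(OCc3ccccc3)cc2)oc2cc(OCOC)cc(OCc3ccccc3)c12 | intermediate
7 | 5-(benzyloxy)-2-[4-(benzyloxy)phenyl]-8-iodo-7-(methoxymethoxy)-4H-chromen-4-one | O=c1cc(-c2ccc(OCc3ccccc3)cc2)oc2c(I)c(OCOC)cc(OCc3ccccc3)c12 | intermediate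
8 | 5-(benzyloxy)-2-[4-(benzyloxy)phenyl]-7-hydroxy-8-iodo-4H-chromen-4-one | O=c1cc(-c2ccc(OCc3ccccc3)cc2)oc2c(I)c(O)cc(OCc3ccccc3)c12 | intermediate
9 | 5-(benzyloxy)-2-[4-(benzyloxy)phenyl]-8-iodo-4-oxo-4H-chromen-7-yl acetate | O=c1cc(-c2ccc(OCc3ccccc3)cc2)oc2c(I)c(OC(C)=O)cc(OCc3ccccc3)c12 | intermediate
10 | 4-benzyloxystyrene | C=Cc1ccc(OCc2ccccc2)cc1 | starting material
11 | 5-(benzyloxy)-2-[4-(benzyloxy)phenyl]-8-[(E)-2-(4-benzyloxyphenyl)ethenyl]-4-oxo-4H-chromen-7-yl acetate | c1(OCc5ccccc5)ccc(/C=C/c2c(OC(C)=O)cc(OCc5ccccc5)c3c(=O)cc(-c4ccc(OCc5ccccc5)cc4)oc23)cc1 | intermediate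
12 | 3,5-bis(benzyloxy)-6-methylidenecyclohexa-2,4-dien-1-one (ortho-quinone methide) | C=C1C(=O)C=C(OCc2ccccc2)C=C1OCc1ccccc1 | intermediate
13 | 8-{(2R,3S)-5,7-bis(benzyloxy)-2-[4-(benzyloxy)phenyl]chroman-3-yl}-5-(benzyloxy)-2-[4-(benzyloxy)phenyl]-4-oxo-4H-chromen-7-yl acetate | C1c2c(OCc5ccccc5)cc(OCc5ccccc5)cc2O[C@@H](c2ccc(OCc5ccccc5)cc2)[C@@H]1c1c(OC(C)=O)cc(OCc5ccccc5)c2c(=O)cc(-c3ccc(OCc5ccccc5)cc3)oc12 | intermediate
14 | 8-{(2R,3R,4R)-5,7-bis(benzyloxy)-2-[4-(benzyloxy)phenyl]-4-hydroxychroman-3-yl}-5-(benzyloxy)-2-[4-(benzyloxy)phenyl]-4-oxo-4H-chromen-7-yl acetate | O[C@H]1c2c(OCc5ccccc5)cc(OCc5ccccc5)cc2O[C@@H](c2ccc(OCc5ccccc5)cc2)[C@@H]1c1c(OC(C)=O)cc(OCc5ccccc5)c2c(=O)cc(-c3ccc(OCc5ccccc5)cc3)oc12 | intermediate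
15 | 8-{(2R,3S)-5,7-bis(benzyloxy)-2-[4-(benzyloxy)phenyl]-4-oxochroman-3-yl}-5-(benzyloxy)-2-[4-(benzyloxy)phenyl]-4-oxo-4H-chromen-7-yl acetate | O=C1c2c(OCc5ccccc5)cc(OCc5ccccc5)cc2O[C@@H](c2ccc(OCc5ccccc5)cc2)[C@@H]1c1c(OC(C)=O)cc(OCc5ccccc5)c2c(=O)cc(-c3ccc(OCc5ccccc5)cc3)oc12 | intermediate
16 | 8-{(2R,3S)-5,7-bis(benzyloxy)-2-[4-(benzyloxy)phenyl]-4-oxochroman-3-yl}-5-(benzyloxy)-2-[4-(benzyloxy)phenyl]-7-hydroxy-4H-chromen-4-one | O=C1c2c(OCc5ccccc5)cc(OCc5ccccc5)cc2O[C@@H](c2ccc(OCc5ccccc5)cc2)[C@@H]1c1c(O)cc(OCc5ccccc5)c2c(=O)cc(-c3ccc(OCc5ccccc5)cc3)oc12 | intermediate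
17 | sodium 8-{(2R,3S)-5,7-bis(benzyloxy)-2-[4-(benzyloxy)phenyl]-4-oxochroman-3-yl}-5-(benzyloxy)-2-[4-(benzyloxy)phenyl]-4-oxo-4H-chromen-7-yl sulfate | O=C1c2c(OCc5ccccc5)cc(OCc5ccccc5)cc2O[C@@H](c2ccc(OCc5ccccc5)cc2)[C@@H]1c1c(OS(=O)(=O)[O-])cc(OCc5ccccc5)c2c(=O)cc(-c3ccc(OCc5ccccc5)cc3)oc12.[Na+] | intermediate
18 | 8-[(2R,3S)-5,7-dihydroxy-2-(4-hydroxyphenyl)-4-oxochroman-3-yl]-5-hydroxy-2-(4-hydroxyphenyl)-4-oxo-4H-chromen-7-yl hydrogen sulfate | O=C1c2c(O)cc(O)cc2O[C@@H](c2ccc(O)cc2)[C@@H]1c1c(OS(=O)(=O)O)cc(O)c2c(=O)cc(-c3ccc(O)cc3)oc12 | target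

**Step count**

Total: 14 steps. Longest linear sequence: 12 steps (apigenin, steps 3–8, then steps 9–14).

**Steps most likely to fail**

Step 9 (key cycloaddition). Three processes may go wrong. The methide may condense with itself or its electron-rich precursor faster than it adds to a hindered, only moderately nucleophilic stilbene. Regiocontrol may erode if charge builds at the flavonyl-bearing carbon. Facial discrimination may be weak because the alkene offers no hydrogen bond to the acid. The fallback gives up catalyst control of absolute configuration and sets out from 3 and 11. The two are heated in toluene at 110 °C without catalyst (thermal loss of water from 3 gives 12), or stirred at room temperature with diphenyl phosphate, which is the established achiral cycloaddition of ortho-quinone methides with electron-rich styrenes. The racemic 2,3-trans chroman, that is 13 together with the mirror-image (2S,3R)-chroman F1, is then resolved by preparative chiral SFC on an amylose carbamate phase. The route is rejoined at 13.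

Step 10 (C4 oxidation). The C4 cation may lose H3 and give the 2H-chromene, which would erase C3, or hydride may be taken from C2, or oxidation may run on before water captures the cation. The fallback sets out from 13 and changes the intermediate. DDQ in CH2Cl2/MeOH traps the cation at once with the homogeneous nucleophile, as in the known C4 etherification of benzylated flavans, and should give the C4 methyl ether F2. A second DDQ oxidation in wet CH2Cl2 then takes the hydride from the ether carbon, and the hemiketal collapses to the ketone with loss of methanol. This bypasses alcohol 14 and step 11 and rejoins the route at 15.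

Step 8 (Heck coupling). Oxidative addition and insertion at the doubly ortho-substituted iodide may be slow, so that reductive loss of iodine competes; the electron-rich styrene may insert the other way round; and the acetate may be lost at 100 °C. The fallback fixes alkene geometry and regiochemistry in the coupling partner and sets out from 8 and 10. Cross-metathesis of 10 with vinylboronic acid pinacol ester (second-generation Grubbs catalyst, CH2Cl2, 40 °C) should give the (E)-styrylboronic acid pinacol ester F3. Suzuki–Miyaura coupling of F3 with iodophenol 8 (Pd(dppf)Cl2, K3PO4, dioxane/H2O, 80 °C; basic, so the ortho-hydroxystilbene cannot cyclise) should give the 7-hydroxystilbene F4. Acetylation (Ac2O, pyridine, DMAP) rejoins the route at 11.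

**Further compounds**

F1 | step 9 | 8-{(2S,3R)-5,7-bis(benzyloxy)-2-[4-(benzyloxy)phenyl]chroman-3-yl}-5-(benzyloxy)-2-[4-(benzyloxy)phenyl]-4-oxo-4H-chromen-7-yl acetate | C1c2c(OCc5ccccc5)cc(OCc5ccccc5)cc2O[C@H](c2ccc(OCc5ccccc5)cc2)[C@H]1c1c(OC(C)=O)cc(OCc5ccccc5)c2c(=O)cc(-c3ccc(OCc5ccccc5)cc3)oc12
F2 | step 10 | 8-{(2R,3R,4R)-5,7-bis(benzyloxy)-2-[4-(benzyloxy)phenyl]-4-methoxychroman-3-yl}-5-(benzyloxy)-2-[4-(benzyloxy)phenyl]-4-oxo-4H-chromen-7-yl acetate | CO[C@H]1c2c(OCc5ccccc5)cc(OCc5ccccc5)cc2O[C@@H](c2ccc(OCc5ccccc5)cc2)[C@@H]1c1c(OC(C)=O)cc(OCc5ccccc5)c2c(=O)cc(-c3ccc(OCc5ccccc5)cc3)oc12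
F3 | step 8 | 2-[(E)-2-(4-benzyloxyphenyl)ethenyl]-4,4,5,5-tetramethyl-1,3,2-dioxaborolane | CC1(C)OB(/C=C/c2ccc(OCc3ccccc3)cc2)OC1(C)C
F4 | step 8 | 5-(benzyloxy)-2-[4-(benzyloxy)phenyl]-8-[(E)-2-(4-benzyloxyphenyl)ethenyl]-7-hydroxy-4H-chromen-4-one | c1(OCc5ccccc5)ccc(/C=C/c2c(O)cc(OCc5ccccc5)c3c(=O)cc(-c4ccc(OCc5ccccc5)cc4)oc23)cc1
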